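Readings and results stem from a simulated flask on assumed constants; noise was put on by code.

One turn of the catalyst in the flask is worth 10.0% of the substrate charged, and against that figure the blue run looked contradictory at first.

in all of them: substrate 0.22 M

| flask | reagent | free catalyst | remark | time |
|---|---|---|---|---|
| blue | 0.077 M | 22 mM | run made earlier |  |
| ochre | 0.12 M | 22 mM | run made earlier |  |
| teal | 0.154 M | 11 mM | run made earlier |  |
| flask | 0.154 M | 22 mM |  | 20 h |

| run | time / h | target / % | substrate / % |
|---|---|---|---|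
| blue | 2.50 | 1.1 | 90.6 |
| blue | 5.00 | 4.3 | 82.9 |
| blue | 6.00 | 6.0 | 81.5 |
| blue | 10.0 | 9.7 | 72.7 |
| blue | 12.0 | 11.7 | 69.4 |
| blue | 15.0 | 13.2 | 65.3 |
| ochre | 2.50 | 1.5 | 88.7 |
| ochre | 5.00 | 6.3 | 81.9 |
| ochre | 6.00 | 5.9 | 78.6 |
| ochre | 10.0 | 13.6 | 69.5 |
| ochre | 12.0 | 15.6 | 65.1 |
| ochre | 15.0 | 19.2 | 60.3 |
| teal | 1.33 | 0.6 | 94.0 |
| teal | 4.00 | 3.6 | 86.9 |
| teal | 8.00 | 5.8 | 77.6 |
| teal | 12.0 | 9.7 | 70.7 |
| teal | 15.0 | 12.7 | 66.4 |

(each reading ± 0.5 percentage points)

1. amount of target in percent of the substrate charged, at 2.0 h, 6.0 h, 12 h and 20 h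

In blue at 15.0 h, substrate had fallen by 34.7%, yet target stood at 13.2%. The gap of 21 percentage points is more than blue's catalyst could hold, since its charge equals 10.0% of the substrate. So, as these readings stand, about 11 points or more stood off the catalyst, and the proposed dormant form is where I put it.

Target, then, was the honest count. Teal had the flask's substrate and reagent charges, so I read the flask from teal in turns.

turns in teal at 12.0 h = target formed / catalyst charged = 1.94

The turn count is target formed over catalyst charged.

target in the flask at 12 h = turns × catalyst charged / substrate charged = 19.4%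

The flask holds twice teal's catalyst, so I expected its charges to fall sooner and took my figure as leaning high.

The forecast gave 1.6%, 9.5%, 20% and 30%, above my figure at 12 h, holding that substrate “is drifting reversibly into the dormant form”.

The flask gave 1.72%, 8.68%, 18.0% and 28.0%, and the forecast stood within the tolerance.

    reagent + free catalyst ⇌ catalyst intermediate A (K = 3.30 M⁻¹, k = 0.0940 M⁻¹ min⁻¹)
    substrate + catalyst intermediate A ⇌ catalyst intermediate B (K = 12.0 M⁻¹, k = 5.20 M⁻¹ min⁻¹)
    catalyst intermediate B → by-product + catalyst intermediate C (k = 0.0120 min⁻¹)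
    catalyst intermediate C → free catalyst + target (k = 0.0190 min⁻¹)
    substrate ⇌ dormant form (K = 0.470, k = 3.90 × 10⁻⁴ min⁻¹)

At 20.0 h the flask held 50.1% substrate and 19.4% dormant form beside its target. In turns, the flask reached 1.80 at 12 h, fewer than the 1.94 read in teal, and 2.80 at 20 h. The reagent, the limiting reagent here, allows 7.00 turns, which is the flask's ceiling of 70.0% target. At 200 h the flask stood at 6.93 turns, with 0.943% of its reagent left.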